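**Plan**

- Retrosynthesis: the lactone C(=O)–O bond is cut first. On ring A the diaryl ether bond (C7–O) and the aryl–carboxyl bond (C6–CO2H) are then cut together.
- These two bonds sit on adjacent carbons next to the oxygen-bearing C5. That arrangement leads back to a chromene-fused aryne (C6≡C7) steered by the C5 ether, a ring-B phenoxide and CO2.
- Ring A: the pyran ring is made first as a chromanone from phloroglucinol (step 1) and turned into the chromene (step 3). The ortho-silyl triflate is then installed by carbamate-directed metalation (steps 5–7).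
- Ring B: methoxyhydroquinone receives its fourth oxygen by bromination and borylation–oxidation, and the prenyl group by directed metalation beside a shielding silyl ether (steps 8–13).
- Forward: the two arenes and CO2 are joined in step 14 with no ring closure. The MOM groups are removed and the seven-membered lactone is closed last (step 16).
- Stereochemistry: the target has no stereocentre; the only one on the way (C4 of carbinol 5) is racemic and is destroyed in the same step.

Key step: step 14

Remark: ring A positions are cited in chromene numbering (O1, C2 to C8a) and ring B positions in the phenol numbering of 22 (C1 carries the nucleophilic oxygen).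

**Route**

Step 1
Reactants: 1 phloroglucinol; 2 3-methylbut-2-enoic acid
Product: 3 5,7-dihydroxy-2,2-dimethylchroman-4-one
Conditions: P2O5, MeSO3H, 70 °C
Reagents that add atoms: 3-methylbut-2-enoic acid (2), CC(C)=CC(=O)O
Why: Friedel–Crafts acylation of the threefold-symmetric triol followed by intramolecular oxa-Michael addition should close the dimethylchromanone without any regiochemical ambiguity.

Step 2
Reactants: 3 5,7-dihydroxy-2,2-dimethylchroman-4-one
Product: 4 5-hydroxy-2,2-dimethyl-4-oxochroman-7-yl diethylcarbamate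
Conditions: Et2NCOCl, K2CO3, MeCN, 60 °C
Reagents that add atoms: N,N-diethylcarbamoyl chloride, CCN(CC)C(Cl)=O
Why: O-carbamoylation should take place only at the free, more acidic 7-hydroxyl because the 5-hydroxyl is locked in a hydrogen bond to the C4 ketone.

Step 3
Reactants: 4 5-hydroxy-2,2-dimethyl-4-oxochroman-7-yl diethylcarbamate
Product: 6 5-hydroxy-2,2-dimethyl-2H-chromen-7-yl diethylcarbamate, via chromanol 5 (not isolated)
Conditions: NaBH4, THF–MeOH, 0 °C → rt; then 2 M aq HCl, rt
Reagents that add atoms: none
Why: Borohydride reduction of the aryl ketone gives benzylic carbinol 5, which, activated by ortho and para oxygens, should undergo acid-catalysed dehydration to the chromene while the carbamate is untouched.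

Step 4
Reactants: 6 5-hydroxy-2,2-dimethyl-2H-chromen-7-yl diethylcarbamate
Product: 7 5-(methoxymethoxy)-2,2-dimethyl-2H-chromen-7-yl diethylcarbamate
Conditions: MOMCl, iPr2NEt, CH2Cl2, 0 °C → rt
Reagents that add atoms: chloromethyl methyl ether, COCCl
Why: O-alkylation (MOM protection) of the 5-hydroxyl, no longer chelated once the ketone is gone, should be straightforward.

Step 5
Reactants: 7 5-(methoxymethoxy)-2,2-dimethyl-2H-chromen-7-yl diethylcarbamate
Product: 9 5-(methoxymethoxy)-2,2-dimethyl-6-(trimethylsilyl)-2H-chromen-7-yl diethylcarbamate, via C6 aryllithium 8 (not isolated)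
Conditions: s-BuLi, TMEDA, THF, −78 °C; then TMSCl, −78 °C → rt
Reagents that add atoms: chlorotrimethylsilane, C[Si](C)(C)Cl
Why: Directed ortho-metalation should occur at C6–H, which lies between the two strongest directors (O-carbamate and MOM ether), whereas C8–H has only the carbamate and the ring ether oxygen; the low temperature suppresses the anionic ortho-Fries shift before the silyl quench.

Step 6
Reactants: 9 5-(methoxymethoxy)-2,2-dimethyl-6-(trimethylsilyl)-2H-chromen-7-yl diethylcarbamate
Product: 10 5-(methoxymethoxy)-2,2-dimethyl-6-(trimethylsilyl)-2H-chromen-7-ol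
Conditions: LiAlH4, THF, 0 °C → rt
Reagents that add atoms: none
Why: Hydride reduction of the aryl carbamate expels the phenoxide, the usual way of removing a diethylcarbamate director; the MOM ether, aryl–silicon bond and chromene alkene are inert to it.

Step 7
Reactants: 10 5-(methoxymethoxy)-2,2-dimethyl-6-(trimethylsilyl)-2H-chromen-7-ol
Product: 11 5-(methoxymethoxy)-2,2-dimethyl-6-(trimethylsilyl)-2H-chromen-7-yl trifluoromethanesulfonate
Conditions: Tf2O, pyridine, CH2Cl2, 0 °C
Reagents that add atoms: trifluoromethanesulfonic anhydride, O=S(=O)(OS(=O)(=O)C(F)(F)F)C(F)(F)F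
Why: O-sulfonylation of the phenol under pyridine buffering should give the ortho-silylaryl triflate aryne precursor without loss of the acid-labile MOM group.

Step 8
Reactants: 12 methoxyhydroquinone
Product: 13 2-methoxy-1,4-bis(methoxymethoxy)benzene
Conditions: MOMCl, iPr2NEt, CH2Cl2, 0 °C → rt, under argon
Reagents that add atoms: chloromethyl methyl ether, COCCl
Why: Double O-alkylation (MOM protection) of both phenols is routine and removes the air sensitivity of the hydroquinone.

Step 9
Reactants: 13 2-methoxy-1,4-bis(methoxymethoxy)benzene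
Product: 14 1-bromo-4-methoxy-2,5-bis(methoxymethoxy)benzene
Conditions: NBS, MeCN, 0 °C → rt
Reagents that add atoms: N-bromosuccinimide, O=C1CCC(=O)N1Br
Why: Electrophilic aromatic bromination should go to the unhindered position para to the methoxy group and ortho to a MOM ether, the usual site for 1,2,4-trialkoxybenzenes.

Step 10
Reactants: 14 1-bromo-4-methoxy-2,5-bis(methoxymethoxy)benzene
Product: 17 4-methoxy-2,5-bis(methoxymethoxy)phenol, via aryllithium 15 (not isolated), via dimethyl arylboronate 16 (not isolated)
Conditions: n-BuLi, THF, −78 °C; B(OMe)3, −78 °C → rt; then 30% H2O2, aq NaOH, 0 °C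
Reagents that add atoms: hydrogen peroxide, OO (the phenol oxygen); trimethyl borate, COB(OC)OC (boron and methoxy groups of 16 only)
Why: Bromine–lithium exchange, borylation and oxidative carbon-to-oxygen migration of the boronate turn the aryl bromide into the phenol under basic conditions that the MOM ethers tolerate.

Step 11
Reactants: 17 4-methoxy-2,5-bis(methoxymethoxy)phenol
Product: 18 triisopropyl[4-methoxy-2,5-bis(methoxymethoxy)phenoxy]silane
Conditions: TIPSCl, imidazole, DMF, rt
Reagents that add atoms: chlorotriisopropylsilane, CC(C)[Si](Cl)(C(C)C)C(C)C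
Why: O-silylation installs a bulky, non-coordinating ether that shields the neighbouring C6–H from lithiation in the next step.

Step 12
Reactants: 18 triisopropyl[4-methoxy-2,5-bis(methoxymethoxy)phenoxy]silane; 19 prenyl bromide
Product: 21 triisopropyl[4-methoxy-2,5-bis(methoxymethoxy)-3-(3-methylbut-2-en-1-yl)phenoxy]silane, via C3 aryllithium 20 (not isolated)
Conditions: n-BuLi, TMEDA, THF, −20 → 0 °C; then CuBr·SMe2 (10 mol %), 19, −78 °C → rt
Reagents that add atoms: prenyl bromide (19), CC(C)=CCBr
Why: Directed ortho-metalation should take place at the hydrogen flanked by the MOM ether and the methoxy group (the other ring hydrogen is blocked by the silyl ether), and copper-catalysed allylic substitution then delivers the linear prenyl group.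

Step 13
Reactants: 21 triisopropyl[4-methoxy-2,5-bis(methoxymethoxy)-3-(3-methylbut-2-en-1-yl)phenoxy]silane
Product: 22 4-methoxy-2,5-bis(methoxymethoxy)-3-(3-methylbut-2-en-1-yl)phenol
Conditions: TBAF, THF, 0 °C
Reagents that add atoms: none
Why: Fluoride-induced desilylation of the aryl silyl ether frees the phenol and leaves the MOM ethers and the prenyl group alone.

Step 14
Reactants: 11 5-(methoxymethoxy)-2,2-dimethyl-6-(trimethylsilyl)-2H-chromen-7-yl trifluoromethanesulfonate; 22 4-methoxy-2,5-bis(methoxymethoxy)-3-(3-methylbut-2-en-1-yl)phenol; 23 carbon dioxide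
Product: 28 7-[4-methoxy-2,5-bis(methoxymethoxy)-3-(3-methylbut-2-en-1-yl)phenoxy]-5-(methoxymethoxy)-2,2-dimethyl-2H-chromene-6-carboxylic acid, via potassium phenoxide 24 (not isolated), via aryne 25 (not isolated), via aryl anion 26 (not isolated), via potassium carboxylate 27 (not isolated)
Conditions: 22 (1.5 equiv), KH, THF, 0 °C; 18-crown-6, KF, CO2 (1 atm); 11 added over 4 h, 0 °C → rt; cold dilute aq HCl work-up
Reagents that add atoms: carbon dioxide (23), O=C=O
Why: Proposed new method: fluoride attack at silicon of 11 with loss of triflate gives aryne 25, whose C6≡C7 bond is polarised by the inductively withdrawing MOM ether on C5, so that the crown-ether-separated phenoxide 24 should add at C7, the terminus remote from that ether, and place the negative charge at C6 between two oxygen-bearing carbons (aryl anion 26). Anion 26 should then be captured at carbon by the excess CO2 to give carboxylate 27, which is protonated to 28 on work-up. The closest known reaction types are the fluoride-triggered three-component coupling of arynes with amines and CO2 to anthranilic acids and the O-arylation of phenols by ortho-silylaryl triflates; the new element is an anionic oxygen nucleophile combined with CO2 as the terminating electrophile. No ring is closed and no stereocentre is formed. Two selectivities are needed: the site of addition, secured by the C5 oxygen substituent, and carboxylation ahead of protonation, for which the phenoxide is made with KH (H2 as the only by-product), the medium is THF free of N–H and O–H donors, and 11 is added slowly to an excess of 24 so that neither fluoride nor carboxylate 27 competes for the aryne.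

Step 15
Reactants: 28 7-[4-methoxy-2,5-bis(methoxymethoxy)-3-(3-methylbut-2-en-1-yl)phenoxy]-5-(methoxymethoxy)-2,2-dimethyl-2H-chromene-6-carboxylic acid
Product: 29 7-[2,5-dihydroxy-4-methoxy-3-(3-methylbut-2-en-1-yl)phenoxy]-5-hydroxy-2,2-dimethyl-2H-chromene-6-carboxylic acid
Conditions: 3 M aq HCl, MeOH, 40 °C
Reagents that add atoms: none
Why: Acid-catalysed acetal exchange with methanol should remove all three phenolic MOM groups under conditions commonly tolerated by prenyl groups and dimethylchromenes.

Step 16
Reactants: 29 7-[2,5-dihydroxy-4-methoxy-3-(3-methylbut-2-en-1-yl)phenoxy]-5-hydroxy-2,2-dimethyl-2H-chromene-6-carboxylic acid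
Product: 30 garcinisidone B
Conditions: DCC, THF (high dilution), 0 °C → rt
Reagents that add atoms: none
Why: Carbodiimide-mediated lactonisation, the classical depsidone ring closure, should engage only the ring-B hydroxyl ortho to the ether oxygen, since it alone can reach the activated carboxyl to form the seven-membered ring.

**Compound list**

1 | phloroglucinol (benzene-1,3,5-triol) | Oc1cc(O)cc(O)c1 | starting material
2 | 3-methylbut-2-enoic acid | CC(C)=CC(=O)O | starting material
3 | 5,7-dihydroxy-2,2-dimethylchroman-4-one | CC1(C)CC(=O)c2c(O)cc(O)cc2O1 | intermediate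
4 | 5-hydroxy-2,2-dimethyl-4-oxochroman-7-yl diethylcarbamate | CCN(CC)C(=O)Oc1cc(O)c2C(=O)CC(C)(C)Oc2c1 | intermediate
5 | 4,5-dihydroxy-2,2-dimethylchroman-7-yl diethylcarbamate (racemic at C4) | CCN(CC)C(=O)Oc1cc(O)c2C(O)CC(C)(C)Oc2c1 | intermediate (not isolated)
6 | 5-hydroxy-2,2-dimethyl-2H-chromen-7-yl diethylcarbamate | CCN(CC)C(=O)Oc1cc(O)c2C=CC(C)(C)Oc2c1 | intermediate
7 | 5-(methoxymethoxy)-2,2-dimethyl-2H-chromen-7-yl diethylcarbamate | CCN(CC)C(=O)Oc1cc(OCOC)c2C=CC(C)(C)Oc2c1 | intermediate
8 | 6-lithio-5-(methoxymethoxy)-2,2-dimethyl-2H-chromen-7-yl diethylcarbamate | CCN(CC)C(=O)Oc1cc2OC(C)(C)C=Cc2c(OCOC)c1[Li] | intermediate (not isolated)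
9 | 5-(methoxymethoxy)-2,2-dimethyl-6-(trimethylsilyl)-2H-chromen-7-yl diethylcarbamate | CCN(CC)C(=O)Oc1cc2OC(C)(C)C=Cc2c(OCOC)c1[Si](C)(C)C | intermediate
10 | 5-(methoxymethoxy)-2,2-dimethyl-6-(trimethylsilyl)-2H-chromen-7-ol | C[Si](C)(C)c1c(O)cc2OC(C)(C)C=Cc2c1OCOC | intermediate
11 | 5-(methoxymethoxy)-2,2-dimethyl-6-(trimethylsilyl)-2H-chromen-7-yl trifluoromethanesulfonate | C[Si](C)(C)c1c(OS(=O)(=O)C(F)(F)F)cc2OC(C)(C)C=Cc2c1OCOC | intermediate (aryne precursor)
12 | methoxyhydroquinone (2-methoxybenzene-1,4-diol) | COc1cc(O)ccc1O | starting material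
13 | 2-methoxy-1,4-bis(methoxymethoxy)benzene | COc1cc(OCOC)ccc1OCOC | intermediate
14 | 1-bromo-4-methoxy-2,5-bis(methoxymethoxy)benzene | COc1cc(OCOC)c(Br)cc1OCOC | intermediate
15 | [4-methoxy-2,5-bis(methoxymethoxy)phenyl]lithium | COc1cc(OCOC)c([Li])cc1OCOC | intermediate (not isolated)
16 | dimethyl [4-methoxy-2,5-bis(methoxymethoxy)phenyl]boronate | COc1cc(OCOC)c(B(OC)OC)cc1OCOC | intermediate (not isolated)
17 | 4-methoxy-2,5-bis(methoxymethoxy)phenol | COc1cc(OCOC)c(O)cc1OCOC | intermediate
18 | triisopropyl[4-methoxy-2,5-bis(methoxymethoxy)phenoxy]silane | COc1cc(OCOC)c(O[Si](C(C)C)(C(C)C)C(C)C)cc1OCOC | intermediate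
19 | prenyl bromide (1-bromo-3-methylbut-2-ene) | CC(C)=CCBr | starting material
20 | 3-lithio derivative of 18 (lithium between the MOM ether and the methoxy group) | COc1c([Li])c(OCOC)c(O[Si](C(C)C)(C(C)C)C(C)C)cc1OCOC | intermediate (not isolated)
21 | triisopropyl[4-methoxy-2,5-bis(methoxymethoxy)-3-(3-methylbut-2-en-1-yl)phenoxy]silane | COc1c(CC=C(C)C)c(OCOC)c(O[Si](C(C)C)(C(C)C)C(C)C)cc1OCOC | intermediate
22 | 4-methoxy-2,5-bis(methoxymethoxy)-3-(3-methylbut-2-en-1-yl)phenol | COc1c(CC=C(C)C)c(OCOC)c(O)cc1OCOC | intermediate (ring-B nucleophile)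
23 | carbon dioxide | O=C=O | starting material
24 | potassium 4-methoxy-2,5-bis(methoxymethoxy)-3-(3-methylbut-2-en-1-yl)phenoxide | COc1c(CC=C(C)C)c(OCOC)c([O-])cc1OCOC.[K+] | intermediate (not isolated)
25 | 6,7-didehydro-5-(methoxymethoxy)-2,2-dimethyl-2H-chromene (aryne, C6≡C7) | COCOC1=C2C=CC(C)(C)OC2=CC#C1 | intermediate (not isolated)
26 | potassium 7-[4-methoxy-2,5-bis(methoxymethoxy)-3-(3-methylbut-2-en-1-yl)phenoxy]-5-(methoxymethoxy)-2,2-dimethyl-2H-chromen-6-ide | COc1c(OCOC)cc(Oc2cc3OC(C)(C)C=Cc3c(OCOC)[c-]2)c(OCOC)c1CC=C(C)C.[K+] | intermediate (not isolated)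
27 | potassium salt of acid 28 | COc1c(OCOC)cc(Oc2cc3OC(C)(C)C=Cc3c(OCOC)c2C(=O)[O-])c(OCOC)c1CC=C(C)C.[K+] | intermediate (not isolated)
28 | 7-[4-methoxy-2,5-bis(methoxymethoxy)-3-(3-methylbut-2-en-1-yl)phenoxy]-5-(methoxymethoxy)-2,2-dimethyl-2H-chromene-6-carboxylic acid | COc1c(OCOC)cc(Oc2cc3OC(C)(C)C=Cc3c(OCOC)c2C(=O)O)c(OCOC)c1CC=C(C)C | intermediate
29 | 7-[2,5-dihydroxy-4-methoxy-3-(3-methylbut-2-en-1-yl)phenoxy]-5-hydroxy-2,2-dimethyl-2H-chromene-6-carboxylic acid | COc1c(O)cc(Oc2cc3OC(C)(C)C=Cc3c(O)c2C(=O)O)c(O)c1CC=C(C)C | intermediate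
30 | garcinisidone B (achiral depsidone) | COc1c(O)cc2c(c1CC=C(C)C)OC(=O)c1c(cc3c(c1O)C=CC(C)(C)O3)O2 | target

**Step count**

Total: 16 steps. Longest linear sequence: 10 steps (steps 1–7, then 14–16); the ring-B branch is 6 steps (8–13).

**Steps most likely to fail**

Step 14. Three processes threaten it. The aryl anion may be protonated before it meets CO2, which would give only the simple diaryl ether. The phenoxide may be tied up by CO2 as its aryl carbonate, which either stops the addition or adds through carbonate oxygen and, after an acyl shift, gives an ester-linked isomer. A second aryne may arylate the product carboxylate. The fallback makes the same two bonds one after the other with known reactions. It sets out from 11: with CsF and I2 in MeCN the aryne is trapped as 6,7-diiodo-5-(methoxymethoxy)-2,2-dimethyl-2H-chromene F1 (aryne diiodination). Iodine–magnesium exchange with iPrMgCl·LiCl in THF at −78 °C is expected at the iodine flanked by the MOM ether, where the aryl–magnesium bond is stabilised by induction and chelation. Quenching with CO2 then gives 7-iodo-5-(methoxymethoxy)-2,2-dimethyl-2H-chromene-6-carboxylic acid F2. An Ullmann condensation of F2 with phenol 22 (CuI, N,N-dimethylglycine, Cs2CO3, dioxane, 90 °C), assisted by the ortho carboxylate, comes back to the route at acid 28.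

Step 5. Metalation may go in part to C8 (between the carbamate and the ring oxygen), the carbamoyl group may migrate to carbon, or the base may add to the styrene-type double bond. The fallback removes the strong carbamate director before silicon is introduced and delivers silicon from oxygen. It sets out from 7: LiAlH4 gives 5-(methoxymethoxy)-2,2-dimethyl-2H-chromen-7-ol F3, and TBSCl with imidazole gives tert-butyl{[5-(methoxymethoxy)-2,2-dimethyl-2H-chromen-7-yl]oxy}dimethylsilane F4. With n-BuLi and TMEDA in THF (−78 → 0 °C) the MOM ether, whose only free ortho position is C6, should direct lithiation there. A retro-Brook shift of the silyl group from oxygen to C6 then gives 6-(tert-butyldimethylsilyl)-5-(methoxymethoxy)-2,2-dimethyl-2H-chromen-7-ol F5. Tf2O and pyridine convert it to 6-(tert-butyldimethylsilyl)-5-(methoxymethoxy)-2,2-dimethyl-2H-chromen-7-yl trifluoromethanesulfonate F6. Used in place of 11 under the conditions of step 14, F6 generates the same aryne 25 and so comes back to the route at acid 28.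

Step 15. Under the acidic deprotection the electron-rich free acid may lose CO2, and the prenyl group may cyclise onto the freed neighbouring hydroxyl. The fallback activates the carboxyl before the phenols are freed, so that no free acid is ever exposed to acid and the lactone forms by acyl transfer. It sets out from 28: pentafluorophenol, DCC and catalytic DMAP in CH2Cl2 give pentafluorophenyl 7-[4-methoxy-2,5-bis(methoxymethoxy)-3-(3-methylbut-2-en-1-yl)phenoxy]-5-(methoxymethoxy)-2,2-dimethyl-2H-chromene-6-carboxylate F7. Brief treatment with HCl in MeOH–THF at rt should strip the MOM groups from this hindered ester and give pentafluorophenyl 7-[2,5-dihydroxy-4-methoxy-3-(3-methylbut-2-en-1-yl)phenoxy]-5-hydroxy-2,2-dimethyl-2H-chromene-6-carboxylate F8. iPr2NEt in dilute THF then lets the ortho hydroxyl of ring B displace pentafluorophenoxide, which comes back to the route at target 30.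

**Further compounds**

F1 | step 14 | 6,7-diiodo-5-(methoxymethoxy)-2,2-dimethyl-2H-chromene | COCOc1c(I)c(I)cc2OC(C)(C)C=Cc12
F2 | step 14 | 7-iodo-5-(methoxymethoxy)-2,2-dimethyl-2H-chromene-6-carboxylic acid | COCOc1c(C(=O)O)c(I)cc2OC(C)(C)C=Cc12
F3 | step 5 | 5-(methoxymethoxy)-2,2-dimethyl-2H-chromen-7-ol | COCOc1cc(O)cc2OC(C)(C)C=Cc12
F4 | step 5 | tert-butyl{[5-(methoxymethoxy)-2,2-dimethyl-2H-chromen-7-yl]oxy}dimethylsilane | COCOc1cc(O[Si](C)(C)C(C)(C)C)cc2OC(C)(C)C=Cc12
F5 | step 5 | 6-(tert-butyldimethylsilyl)-5-(methoxymethoxy)-2,2-dimethyl-2H-chromen-7-ol | COCOc1c([Si](C)(C)C(C)(C)C)c(O)cc2OC(C)(C)C=Cc12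
F6 | step 5 | 6-(tert-butyldimethylsilyl)-5-(methoxymethoxy)-2,2-dimethyl-2H-chromen-7-yl trifluoromethanesulfonate | COCOc1c([Si](C)(C)C(C)(C)C)c(OS(=O)(=O)C(F)(F)F)cc2OC(C)(C)C=Cc12
F7 | step 15 | pentafluorophenyl 7-[4-methoxy-2,5-bis(methoxymethoxy)-3-(3-methylbut-2-en-1-yl)phenoxy]-5-(methoxymethoxy)-2,2-dimethyl-2H-chromene-6-carboxylate | COc1c(OCOC)cc(Oc2cc3OC(C)(C)C=Cc3c(OCOC)c2C(=O)Oc2c(F)c(F)c(F)c(F)c2F)c(OCOC)c1CC=C(C)C
F8 | step 15 | pentafluorophenyl 7-[2,5-dihydroxy-4-methoxy-3-(3-methylbut-2-en-1-yl)phenoxy]-5-hydroxy-2,2-dimethyl-2H-chromene-6-carboxylate | COc1c(O)cc(Oc2cc3OC(C)(C)C=Cc3c(O)c2C(=O)Oc2c(F)c(F)c(F)c(F)c2F)c(O)c1CC=C(C)C
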